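The teal run, with equal charges of starting material and partner, gives you a scale. If the rate is first in each, the reciprocal of c(starting material) climbs by exactly the time integral of the rate constant.

| flask | starting material | partner | time |
|---|---|---|---|
| green | 0.600 M | 0.900 M |  |
| teal | 0.900 M | 0.900 M |  |
| amber | 0.200 M | 1.80 M | 110 min |

| run | time / min | [starting material] / M |
|---|---|---|
| green run | 6.3 | 0.546 |
| green run | 19 | 0.463 |
| green run | 36 | 0.405 |
| green run | 57 | 0.351 |
| green run | 82 | 0.300 |
| green run | 110 | 0.262 |
| teal run | 6.3 | 0.809 |
| teal run | 19 | 0.692 |
| teal run | 36 | 0.614 |
| teal run | 57 | 0.541 |
| teal run | 82 | 0.489 |
| teal run | 110 | 0.435 |

(each reading ± 0.006 M)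

1. the exponent of [starting material] in the starting rate at the charge of the green run (at the point where two percent of the starting material have become product) (one fixed amount of product, the same in the runs compared)
2. starting material in the amber run at 110 min, as a share of the starting material charged

- Overall: starting material + partner -> product.
- Constant volume, constant temperature.
- An order is taken over about fifteen percent of the charge, up and down.

My quantity is that integral at the time asked, the exposure 1.19 /M, read from the last teal reading. The green run, through its own integrated second-order law, gives 1.19 /M. So I take an order of 1 in starting material and carry the exposure, as a function of time, to the amber flask.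

Here is my curve for amber. The rate constant read from the first teal reading sets the starting slope:

k = 0.0198 /M/min, slope = 0.00714 M/min

Falling to half the charge in the amber flask takes this exposure:

0.397 /M

The teal run passes that between 19 min and 36 min. The last teal interval reads a constant of 0.00907 /M/min, about half the first reading, so I let my amber curve bend on the same clock. At 110 min the integrated law gives:

1.60 M is the gap between the charges
c(starting material) = 0.0270 M, a share of 13.5%

Starting material is the limiting reagent. In my reckoning c(partner) in the amber flask ends near 1.63 M, so the decay is nearly pseudo-first-order, and c(starting material) is still falling at 3.99 × 10⁻⁴ M/min.

The forecast gives an order of 1 (0.8 to 1.25) and 22% (12.5% to 29%). It reads the amber time “as a hold before mixing”, whereas I count it as reaction time, so my share is lower.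

The flask gives an order of 1.1 and 14.4% in the amber run.

    starting material + 2 partner → product + partner (0.02046 /M²/min)
    2 partner → lost reagent (0.007440 /M/min)
    starting material → decomposed substrate (0.002430 /min)

Run backward through the same law, that share is an exposure of 1.15 /M, against 1.19 /M from the teal run. The teal run reached a quarter of its charge as product at 36.2 min, which is 0.225 M of product, while its reading at 36 min has lost 0.286 M of starting material. Counted on product, the teal exposure there is 0.370 /M, and counted on the reading it is 0.518 /M.

All runs were computed with constants of no real substance; the scatter is artificial.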